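## Retrosynthetic overview

1. Target 17 ⇐ desilylation at O3 of 16 ⇐ benzoylation of the C2 hydroxyl of 15 ⇐ hydrolysis of the trans-fused O1/O2 acetonide of enone 14 ⇐ cyclohexene 11 (silylation at O3, then deprotection and oxidation at C6).
2. Cyclohexene 11 ⇐ ring-closing metathesis (C4=C5) of acyclic diene 10; this is the only ring of the target and it is closed late.
3. Diene 10 ⇐ reductive opening of the branched γ-lactone 8 and benzoylation at O7; the C1–C6 bond ⇐ aldol addition of the lithium enolate of vinyl lactone 4 to acrolein, with the cis-fused dioxolane fixing the quaternary centre C1.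
4. Vinyl lactone 4 ⇐ L-gulono-1,4-lactone 1, which supplies C2 and C3. Ring order: the γ-lactone (from 1) and the dioxolane (step 1) are scaffolds, opened in steps 6 and 12; the carbocycle forms in step 8.

Assumption: locants C1–C7 in the text are those of the target (ring C1–C6, C7 = exocyclic CH2O carbon; sugar carbons 1–5 become C7, C1, C2, C3, C4), and the C6 carbinol centre made in step 4 is carried as both epimers (no stereo mark in the SMILES) until it is oxidised in step 11.

## Route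

Step 1
Reactants: 1 L-gulono-1,4-lactone
Product: 2 2,3:5,6-di-O-isopropylidene-L-gulono-1,4-lactone
Conditions: Me2C(OMe)2 (4 equiv), TsOH·H2O (cat.), DMF, rt
Reagents that add atoms: 2,2-dimethoxypropane, COC(C)(C)OC
Why: Acid-catalysed transacetalisation places isopropylidene acetals on the cis-2,3-diol and on the terminal 5,6-diol without touching any stereocentre.

Step 2
Reactants: 2 2,3:5,6-di-O-isopropylidene-L-gulono-1,4-lactone
Product: 3 2,3-O-isopropylidene-L-gulono-1,4-lactone
Conditions: AcOH/H2O (7:3), rt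
Reagents that add atoms: none
Why: Selective acetal hydrolysis, because the terminal 5,6-dioxolane is cleaved much faster than the dioxolane cis-fused to the lactone ring.

Step 3
Reactants: 3 2,3-O-isopropylidene-L-gulono-1,4-lactone
Product: 4 5,6-dideoxy-2,3-O-isopropylidene-D-lyxo-hex-5-enono-1,4-lactone
Conditions: PPh3, I2, imidazole, toluene, 110 °C
Reagents that add atoms: none
Why: Garegg–Samuelsson deoxygenation converts the vicinal diol into the terminal alkene, which removes the sugar C5 stereocentre and leaves the three ring stereocentres untouched.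

Step 4
Reactants: 4 5,6-dideoxy-2,3-O-isopropylidene-D-lyxo-hex-5-enono-1,4-lactone; 5 acrolein
Product: 7 5,6-dideoxy-2-C-[(1RS)-1-hydroxyprop-2-en-1-yl]-2,3-O-isopropylidene-D-lyxo-hex-5-enono-1,4-lactone, via lithium enolate C9H11LiO4 6 (not isolated)
Conditions: LiN(iPr)2 (1.1 equiv), THF, −78 °C; then 5 (1.5 equiv), −78 °C; AcOH quench at −78 °C
Reagents that add atoms: none
Why: Intermolecular aldol addition of the lactone lithium enolate to the aldehyde carbon of acrolein (1,2-addition under kinetic control), in which the dioxolane must stay cis-fused so the aldehyde can only approach the convex face anti to the acetonide and the C3 vinyl group, setting the quaternary centre C1 as one configuration while C6 forms as an epimer mixture that is oxidised away later.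

Step 5
Reactants: 7 5,6-dideoxy-2-C-[(1RS)-1-hydroxyprop-2-en-1-yl]-2,3-O-isopropylidene-D-lyxo-hex-5-enono-1,4-lactone
Product: 8 5,6-dideoxy-2,3-O-isopropylidene-2-C-[(1RS)-1-(triethylsilyloxy)prop-2-en-1-yl]-D-lyxo-hex-5-enono-1,4-lactone
Conditions: TESOTf, 2,6-lutidine, CH2Cl2, −78 → 0 °C
Reagents that add atoms: triethylsilyl trifluoromethanesulfonate, CC[Si](CC)(CC)OS(=O)(=O)C(F)(F)F
Why: Silylation with a silyl triflate caps the hindered β-hydroxyl under non-basic cold conditions, which blocks retro-aldol cleavage and marks O6 for later selective release.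

Step 6
Reactants: 8 5,6-dideoxy-2,3-O-isopropylidene-2-C-[(1RS)-1-(triethylsilyloxy)prop-2-en-1-yl]-D-lyxo-hex-5-enono-1,4-lactone
Product: 9 {(4R,5S)-5-[(1R)-1-hydroxyprop-2-en-1-yl]-2,2-dimethyl-4-[(1RS)-1-(triethylsilyloxy)prop-2-en-1-yl]-1,3-dioxolan-4-yl}methanol
Conditions: LiBH4, THF, 0 °C → rt; aq. NH4Cl work-up
Reagents that add atoms: none
Why: Hydride reduction of the lactone gives the 1,4-diol (primary O7–H and secondary O3–H) and leaves the silyl ether, acetonide, alkenes and all stereocentres unchanged.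

Step 7
Reactants: 9 {(4R,5S)-5-[(1R)-1-hydroxyprop-2-en-1-yl]-2,2-dimethyl-4-[(1RS)-1-(triethylsilyloxy)prop-2-en-1-yl]-1,3-dioxolan-4-yl}methanol
Product: 10 {(4R,5S)-5-[(1R)-1-hydroxyprop-2-en-1-yl]-2,2-dimethyl-4-[(1RS)-1-(triethylsilyloxy)prop-2-en-1-yl]-1,3-dioxolan-4-yl}methyl benzoate
Conditions: BzCl (1.05 equiv), pyridine, CH2Cl2, −40 → −10 °C
Reagents that add atoms: benzoyl chloride, O=C(Cl)c1ccccc1
Why: Regioselective O-acylation under kinetic control, the primary hydroxyl reacting faster than the secondary allylic one with a near-stoichiometric amount of acid chloride at low temperature.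

Step 8
Reactants: 10 {(4R,5S)-5-[(1R)-1-hydroxyprop-2-en-1-yl]-2,2-dimethyl-4-[(1RS)-1-(triethylsilyloxy)prop-2-en-1-yl]-1,3-dioxolan-4-yl}methyl benzoate
Product: 11 [(1R,2S,3R,6RS)-3-hydroxy-1,2-(isopropylidenedioxy)-6-(triethylsilyloxy)cyclohex-4-en-1-yl]methyl benzoate
Conditions: second-generation Grubbs catalyst RuCl2(=CHPh)(PCy3)(H2IMes) (5 mol%), CH2Cl2 (5 mM), 40 °C
Reagents that add atoms: none
Why: Ring-closing metathesis of the two vinyl groups closes the six-membered carbocycle (C4=C5) with loss of ethylene, the catalyst loading at the vinyl group next to the free C3 hydroxyl, and no stereocentre is touched.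

Step 9
Reactants: 11 [(1R,2S,3R,6RS)-3-hydroxy-1,2-(isopropylidenedioxy)-6-(triethylsilyloxy)cyclohex-4-en-1-yl]methyl benzoate
Product: 12 [(1R,2S,3R,6RS)-1,2-(isopropylidenedioxy)-6-(triethylsilyloxy)-3-(triisopropylsilyloxy)cyclohex-4-en-1-yl]methyl benzoate
Conditions: TIPSOTf, 2,6-lutidine, CH2Cl2, 0 °C → rt
Reagents that add atoms: triisopropylsilyl trifluoromethanesulfonate, CC(C)[Si](C(C)C)(C(C)C)OS(=O)(=O)C(F)(F)F
Why: Silylation of the only free hydroxyl puts an acid-robust silyl ether on O3 that survives the later triethylsilyl cleavage and acetonide hydrolysis.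

Step 10
Reactants: 12 [(1R,2S,3R,6RS)-1,2-(isopropylidenedioxy)-6-(triethylsilyloxy)-3-(triisopropylsilyloxy)cyclohex-4-en-1-yl]methyl benzoate
Product: 13 [(1S,2S,3R,6RS)-6-hydroxy-1,2-(isopropylidenedioxy)-3-(triisopropylsilyloxy)cyclohex-4-en-1-yl]methyl benzoate
Conditions: HF·pyridine, pyridine, THF, 0 °C
Reagents that add atoms: none
Why: Selective desilylation, the triethylsilyl ether being cleaved by buffered HF far faster than the triisopropylsilyl ether, while the benzoate and the acetonide survive (the C1 descriptor changes only through priorities).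

Step 11
Reactants: 13 [(1S,2S,3R,6RS)-6-hydroxy-1,2-(isopropylidenedioxy)-3-(triisopropylsilyloxy)cyclohex-4-en-1-yl]methyl benzoate
Product: 14 [(1R,2S,3R)-1,2-(isopropylidenedioxy)-6-oxo-3-(triisopropylsilyloxy)cyclohex-4-en-1-yl]methyl benzoate
Conditions: Dess–Martin periodinane, pyridine, CH2Cl2, 0 °C → rt
Reagents that add atoms: none
Why: Dess–Martin oxidation of the only free (allylic, secondary) hydroxyl gives the enone and merges both C6 epimers into one compound.

Step 12
Reactants: 14 [(1R,2S,3R)-1,2-(isopropylidenedioxy)-6-oxo-3-(triisopropylsilyloxy)cyclohex-4-en-1-yl]methyl benzoate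
Product: 15 [(1R,2S,3R)-1,2-dihydroxy-6-oxo-3-(triisopropylsilyloxy)cyclohex-4-en-1-yl]methyl benzoate
Conditions: TFA/H2O (9:1), CH2Cl2, 0 °C
Reagents that add atoms: none
Why: Acid hydrolysis of the strained trans-fused acetonide is fast at 0 °C, under which the secondary triisopropylsilyl ether, the benzoate and the enone are stable.

Step 13
Reactants: 15 [(1R,2S,3R)-1,2-dihydroxy-6-oxo-3-(triisopropylsilyloxy)cyclohex-4-en-1-yl]methyl benzoate
Product: 16 [(1R,2S,3R)-2-(benzoyloxy)-1-hydroxy-6-oxo-3-(triisopropylsilyloxy)cyclohex-4-en-1-yl]methyl benzoate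
Conditions: BzCl, pyridine, DMAP (cat.), CH2Cl2, 0 °C → rt
Reagents that add atoms: benzoyl chloride, O=C(Cl)c1ccccc1
Why: Nucleophile-catalysed acylation esterifies the secondary C2 hydroxyl, while the tertiary α-keto hydroxyl at C1 is too hindered to react and the mild base avoids retro-aldol cleavage.

Step 14
Reactants: 16 [(1R,2S,3R)-2-(benzoyloxy)-1-hydroxy-6-oxo-3-(triisopropylsilyloxy)cyclohex-4-en-1-yl]methyl benzoate
Product: 17 [(1R,2S,3R)-2-(benzoyloxy)-1,3-dihydroxy-6-oxocyclohex-4-en-1-yl]methyl benzoate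
Conditions: HF·pyridine, THF, 0 °C → rt
Reagents that add atoms: none
Why: Acidic fluoride desilylation frees the C3 hydroxyl without the C2→C3 benzoyl migration that basic fluoride could cause, leaving benzoates, enone and tertiary alcohol intact.

## Compound list

1 | L-gulono-1,4-lactone | O=C1[C@@H](O)[C@@H](O)[C@@H]([C@@H](O)CO)O1 | starting material
2 | 2,3:5,6-di-O-isopropylidene-L-gulono-1,4-lactone | O=C1[C@H]2OC(C)(C)O[C@H]2[C@@H]([C@@H]3COC(C)(C)O3)O1 | intermediate
3 | 2,3-O-isopropylidene-L-gulono-1,4-lactone | O=C1[C@H]2OC(C)(C)O[C@H]2[C@@H]([C@@H](O)CO)O1 | intermediate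
4 | 5,6-dideoxy-2,3-O-isopropylidene-D-lyxo-hex-5-enono-1,4-lactone | O=C1[C@H]2OC(C)(C)O[C@H]2[C@@H](C=C)O1 | intermediate
5 | acrolein (prop-2-enal) | C=CC=O | starting material
6 | lithium enolate C9H11LiO4 of lactone 4 (enolate C1=C7, dioxolane and vinyl-bearing centres unchanged; not isolated) | [Li+].[O-]C1=C2OC(C)(C)O[C@H]2[C@@H](C=C)O1 | intermediate
7 | 5,6-dideoxy-2-C-[(1RS)-1-hydroxyprop-2-en-1-yl]-2,3-O-isopropylidene-D-lyxo-hex-5-enono-1,4-lactone | O=C1[C@@]2(C(O)C=C)OC(C)(C)O[C@H]2[C@@H](C=C)O1 | intermediate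
8 | 5,6-dideoxy-2,3-O-isopropylidene-2-C-[(1RS)-1-(triethylsilyloxy)prop-2-en-1-yl]-D-lyxo-hex-5-enono-1,4-lactone | O=C1[C@@]2(C(O[Si](CC)(CC)CC)C=C)OC(C)(C)O[C@H]2[C@@H](C=C)O1 | intermediate
9 | {(4R,5S)-5-[(1R)-1-hydroxyprop-2-en-1-yl]-2,2-dimethyl-4-[(1RS)-1-(triethylsilyloxy)prop-2-en-1-yl]-1,3-dioxolan-4-yl}methanol | OC[C@@]1(C(O[Si](CC)(CC)CC)C=C)OC(C)(C)O[C@H]1[C@H](O)C=C | intermediate
10 | {(4R,5S)-5-[(1R)-1-hydroxyprop-2-en-1-yl]-2,2-dimethyl-4-[(1RS)-1-(triethylsilyloxy)prop-2-en-1-yl]-1,3-dioxolan-4-yl}methyl benzoate | O=C(OC[C@@]1(C(O[Si](CC)(CC)CC)C=C)OC(C)(C)O[C@H]1[C@H](O)C=C)c1ccccc1 | intermediate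
11 | [(1R,2S,3R,6RS)-3-hydroxy-1,2-(isopropylidenedioxy)-6-(triethylsilyloxy)cyclohex-4-en-1-yl]methyl benzoate | O=C(OC[C@@]12OC(C)(C)O[C@H]1[C@H](O)C=CC2O[Si](CC)(CC)CC)c1ccccc1 | intermediate
12 | [(1R,2S,3R,6RS)-1,2-(isopropylidenedioxy)-6-(triethylsilyloxy)-3-(triisopropylsilyloxy)cyclohex-4-en-1-yl]methyl benzoate | O=C(OC[C@@]12OC(C)(C)O[C@H]1[C@H](O[Si](C(C)C)(C(C)C)C(C)C)C=CC2O[Si](CC)(CC)CC)c1ccccc1 | intermediate
13 | [(1S,2S,3R,6RS)-6-hydroxy-1,2-(isopropylidenedioxy)-3-(triisopropylsilyloxy)cyclohex-4-en-1-yl]methyl benzoate | O=C(OC[C@@]12OC(C)(C)O[C@H]1[C@H](O[Si](C(C)C)(C(C)C)C(C)C)C=CC2O)c1ccccc1 | intermediate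
14 | [(1R,2S,3R)-1,2-(isopropylidenedioxy)-6-oxo-3-(triisopropylsilyloxy)cyclohex-4-en-1-yl]methyl benzoate | O=C(OC[C@@]12OC(C)(C)O[C@H]1[C@H](O[Si](C(C)C)(C(C)C)C(C)C)C=CC2=O)c1ccccc1 | intermediate
15 | [(1R,2S,3R)-1,2-dihydroxy-6-oxo-3-(triisopropylsilyloxy)cyclohex-4-en-1-yl]methyl benzoate | O=C(OC[C@@]1(O)[C@@H](O)[C@H](O[Si](C(C)C)(C(C)C)C(C)C)C=CC1=O)c1ccccc1 | intermediate
16 | [(1R,2S,3R)-2-(benzoyloxy)-1-hydroxy-6-oxo-3-(triisopropylsilyloxy)cyclohex-4-en-1-yl]methyl benzoate | O=C(OC[C@@]1(O)[C@@H](OC(=O)c2ccccc2)[C@H](O[Si](C(C)C)(C(C)C)C(C)C)C=CC1=O)c1ccccc1 | intermediate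
17 | [(1R,2S,3R)-2-(benzoyloxy)-1,3-dihydroxy-6-oxocyclohex-4-en-1-yl]methyl benzoate | O=C(OC[C@]1(O)C(=O)C=C[C@@H](O)[C@@H]1OC(=O)c1ccccc1)c1ccccc1 | target

## Step count and risks

Total step count: 14. Longest linear sequence: 14 steps (1 → 17); acrolein 5 enters at step 4.

Steps most likely to fail:

Step 4 (aldol of the lactone enolate). The enolate may β-eliminate the acetonide oxygen or the adduct may revert by retro-aldol. The fallback makes the same C1–C6 bond by a crossed aldol with formaldehyde at the lactol stage and sets out from 4. Reduction with iBu2AlH (CH2Cl2, −78 °C) gives 5,6-dideoxy-2,3-O-isopropylidene-D-lyxo-hex-5-enofuranose F1. Aqueous formaldehyde with K2CO3 in methanol at 65 °C gives 5,6-dideoxy-2-C-(hydroxymethyl)-2,3-O-isopropylidene-D-lyxo-hex-5-enofuranose F2, again by attack anti to the dioxolane. Excess Dess–Martin periodinane oxidises both the lactol and the primary alcohol to 5,6-dideoxy-2-C-formyl-2,3-O-isopropylidene-D-lyxo-hex-5-enono-1,4-lactone F3. CH2=CHMgBr in THF at −78 °C then adds to the aldehyde only, and the route is rejoined at 7.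

Step 7 (regioselective benzoylation). The primary hydroxyl is neopentyl-like and may not be distinguished well enough from the secondary allylic one. The fallback postpones the benzoate and uses the more selective primary silylation, setting out from 9. TBSCl with imidazole in DMF at 0 °C gives the C7 tert-butyldimethylsilyl ether of diol 9 F4. Ring-closing metathesis as in step 8 gives the O7-silylated cyclohexenol F5. TIPSOTf with 2,6-lutidine gives its C3 triisopropylsilyl ether F6. HF·pyridine removes the triethylsilyl and the primary tert-butyldimethylsilyl groups but not the secondary triisopropylsilyl group, giving the C6,C7-diol F7. Benzoyl chloride in pyridine at −20 °C then has to choose only between the primary hydroxyl and the very hindered C6 carbinol, and the route is rejoined at 13.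

Step 8 (ring-closing metathesis). One vinyl group sits next to a quaternary centre and a silyloxy group, and the ring formed is trans-fused to the dioxolane. The fallback closes the ring at the enone oxidation level and sets out from 10. TIPSOTf with 2,6-lutidine gives the C3 triisopropylsilyl ether of diene 10 F8. HF·pyridine with pyridine at 0 °C gives the C6 allylic alcohol F9. Dess–Martin periodinane gives the vinyl ketone F10, in which the carbon next to C1 is now planar. Ring-closing metathesis of this dienone with second-generation Hoveyda–Grubbs catalyst RuCl2(=CH-C6H4-2-OiPr)(H2IMes) in toluene at 80 °C gives the enone directly, and the route is rejoined at 14.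

## Further compounds

F1 | step 4 | 5,6-dideoxy-2,3-O-isopropylidene-D-lyxo-hex-5-enofuranose (anomeric mixture) | OC1[C@H]2OC(C)(C)O[C@H]2[C@@H](C=C)O1
F2 | step 4 | 5,6-dideoxy-2-C-(hydroxymethyl)-2,3-O-isopropylidene-D-lyxo-hex-5-enofuranose (anomeric mixture) | OC1[C@@]2(CO)OC(C)(C)O[C@H]2[C@@H](C=C)O1
F3 | step 4 | 5,6-dideoxy-2-C-formyl-2,3-O-isopropylidene-D-lyxo-hex-5-enono-1,4-lactone | O=C1[C@@]2(C=O)OC(C)(C)O[C@H]2[C@@H](C=C)O1
F4 | step 7 | C7 tert-butyldimethylsilyl ether of diol 9 | CC(C)(C)[Si](C)(C)OC[C@@]1(C(O[Si](CC)(CC)CC)C=C)OC(C)(C)O[C@H]1[C@H](O)C=C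
F5 | step 7 | O7-tert-butyldimethylsilyl analogue of cyclohexenol 11 | CC(C)(C)[Si](C)(C)OC[C@@]12OC(C)(C)O[C@H]1[C@H](O)C=CC2O[Si](CC)(CC)CC
F6 | step 7 | C3 triisopropylsilyl ether of F5 | CC(C)(C)[Si](C)(C)OC[C@@]12OC(C)(C)O[C@H]1[C@H](O[Si](C(C)C)(C(C)C)C(C)C)C=CC2O[Si](CC)(CC)CC
F7 | step 7 | C6,C7-diol (13 without its benzoate) | OC[C@@]12OC(C)(C)O[C@H]1[C@H](O[Si](C(C)C)(C(C)C)C(C)C)C=CC2O
F8 | step 8 | C3 triisopropylsilyl ether of diene 10 | O=C(OC[C@@]1(C(O[Si](CC)(CC)CC)C=C)OC(C)(C)O[C@H]1[C@H](O[Si](C(C)C)(C(C)C)C(C)C)C=C)c1ccccc1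
F9 | step 8 | C6 allylic alcohol from F8 (both C6 epimers) | O=C(OC[C@@]1(C(O)C=C)OC(C)(C)O[C@H]1[C@H](O[Si](C(C)C)(C(C)C)C(C)C)C=C)c1ccccc1
F10 | step 8 | C6 vinyl ketone from F9 | O=C(OC[C@@]1(C(=O)C=C)OC(C)(C)O[C@H]1[C@H](O[Si](C(C)C)(C(C)C)C(C)C)C=C)c1ccccc1
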